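**Assumption:** racemic alcohol 6 is resolved in Step 4 by Sharpless kinetic resolution. The (S)-carbinol reacts fast with L-(+)-DET and gives the required cis-epoxide. The intramolecular Diels–Alder (Step 7) is assumed to give the cis-fused lactone with the C2 side chain on the convex face.

**Retrosynthetic overview**
- **Key step (dearomatization):** 2-methylfuran is opened oxidatively to (E)-4-oxopent-2-enal, a masked C14–C17 unit with the E-enone that later fixes the trans C1/C14 relationship. Vinyl-titanium addition and Sharpless kinetic resolution then build the C2–C4 carbinol/epoxide unit.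
- **Ring order:** (i) one intramolecular Diels–Alder of the β-keto-ester silyl dienol on the γ-acyloxy enone forms the cyclohexane and the γ-lactone (C1, C10, C14; C11/C12 as enol ether). (ii) 7-exo opening of the C3–C4 epoxide by C16–OH forms the oxepane. (iii) Lactol oxocarbenium allylation forms the THF C9–C8 bond. (iv) An intramolecular Nozaki–Hiyama–Kishi (NHK) reaction closes the oxonane (C6–C7).
- **Endgame:** oxidize C6 to the enone, then acetylate C11.

---

**Step 1**
Reactants: 1, 2-methylfuran
Product: 2, (E)-4-oxopent-2-enal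
Conditions: NBS, pyridine, NaHCO3, THF/H2O, –10 °C; then I2 (cat.), CH2Cl2, rt
Reagents that add atoms: water, O
Why: Oxidative furan ring opening (Kobayashi/Achmatowicz-type) gives the Z-enedial, and I2-catalysed isomerization gives the E-enone that later fixes the trans C1/C14 relationship.

**Step 2**
Reactants: 3, 3-(4-methoxybenzyloxy)propanal; 4, ethyltriphenylphosphonium bromide
Product: 5, (Z)-4-iodopent-3-en-1-yl PMB ether
Conditions: 4, NaHMDS, THF; I2; NaHMDS, HMPA, –78 °C; then 3
Reagents that add atoms: iodine, II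
Why: Stork–Zhao-type Wittig via the iodo-ylide gives the (Z)-trisubstituted vinyl iodide, which puts C2 and C5 cis as required for the cis-epoxide.

**Step 3**
Reactants: 5; 2
Product: 6, racemic (3E,6Z)-5-hydroxy-6-methyl-9-(PMBO)nona-3,6-dien-2-one
Conditions: t-BuLi, Et2O, –78 °C; ClTi(OiPr)3; then 2, –78 °C
Reagents that add atoms: none
Why: The vinyl-titanium reagent adds chemoselectively (Reetz) to the aldehyde over the ketone and enone; C2 is formed racemic and resolved in Step 4.

**Step 4**
Reactants: 6
Product: 7, epoxy alcohol ((S)-carbinol C2, cis-epoxide C3/C4)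
Conditions: Ti(OiPr)4, L-(+)-DET, TBHP (0.6 equiv), 4 Å MS, CH2Cl2, –20 °C
Reagents that add atoms: tert-butyl hydroperoxide, CC(C)(C)OO (oxygen)
Why: Sharpless kinetic resolution; the matched (S)-alcohol is epoxidized from the face that sets C3/C4 as in the target (the enone is inert to Ti/TBHP).

**Step 5**
Reactants: 8, Meldrum's acid; 9, methacryloyl chloride
Product: 10, 5-methacryloyl Meldrum's acid
Conditions: pyridine, CH2Cl2, 0 °C → rt
Reagents that add atoms: none
Why: C-acylation of Meldrum's acid prepares an acylketene precursor carrying the isopropenyl ketone that will become the diene.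

**Step 6**
Reactants: 7; 10
Product: 11, β-keto ester of the C2 alcohol
Conditions: MeCN, 80 °C
Reagents that add atoms: none
Why: Thermolysis of 10 gives the acylketene (loses acetone and CO2), which the secondary alcohol traps; C2 is untouched.

**Step 7**
Reactants: 11
Product: 12, lactone-fused cyclohexene with C11 TBS enol ether and C15 acetyl
Conditions: TBSOTf, Et3N, CH2Cl2, –78 → 0 °C; then toluene, BHT, 110 °C
Reagents that add atoms: TBSOTf, CC(C)(C)[Si](C)(C)OS(=O)(=O)C(F)(F)F
Why: Intramolecular Diels–Alder (ester tether) between the 2-silyloxydiene C10=C11–C12=C13 and the E-enone C14=C1; the E-enone gives trans C1/C14, the three-atom ester tether forces the cis-fused γ-lactone, and the side chain at C2 sits on the convex face. Proposed new method: type-1 IMDA of the TBS-dienol of a β-keto ester tethered through a γ-acyloxy E-enone; closest known is the lactone-forming IMDA of allyl 2-silyloxy-2,4-dienoates, with the push–pull diene and activated enone expected to lower the barrier.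

**Step 8**
Reactants: 12
Product: 13, isopropenyl compound
Conditions: Ph3PCH3Br, KOtBu, THF, 0 °C
Reagents that add atoms: methylenetriphenylphosphorane, C=P(c1ccccc1)(c1ccccc1)c1ccccc1 (CH2)
Why: Wittig methylenation of the methyl ketone supplies C16; base also equilibrates C14 α to the ketone to the equatorial (trans) epimer.

**Step 9**
Reactants: 13
Product: 14, C11 alcohol with C12 methyl set
Conditions: TBAF, AcOH, THF, –78 °C; then Zn(BH4)2, –78 °C
Reagents that add atoms: none
Why: Fluoride unmasks the enol, which is protonated from the convex face so Me at C12 is down (the concave face is blocked by the lactone), and chelation-controlled hydride delivery from the convex face gives C11–OH down. Proposed new method: one-pot kinetic protonation/reduction of the β-keto lactone silyl enol ether; closest known is kinetic protonation and Zn(BH4)2 reduction of β-keto esters, with C12 trapped as the contra-thermodynamic axial-Me epimer.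

**Step 10**
Reactants: 14
Product: 15, C11 TBS ether
Conditions: TBSCl, imidazole, DMF, 40 °C
Reagents that add atoms: TBSCl, CC(C)(C)[Si](C)(C)Cl
Why: Silylation under non-acidic conditions protects C11–OH and leaves the tertiary epoxide intact.

**Step 11**
Reactants: 15
Product: 16, primary alcohol at C16
Conditions: 9-BBN, THF, 0 °C → rt; then NaBO3·4H2O, THF/H2O
Reagents that add atoms: hydrogen peroxide equivalent from perborate, OO
Why: 9-BBN hydroboration of the 1,1-disubstituted alkene is anti-Markovnikov, so C16 carries the oxygen; H is delivered to C15 from the less hindered face, and C15 epimers are separated at Step 12.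

**Step 12**
Reactants: 16
Product: 17, oxepane with C4–OH
Conditions: CSA (10 mol%), CH2Cl2, 0 °C
Reagents that add atoms: none
Why: 7-exo-tet opening of the C3–C4 epoxide by C16–OH at the tertiary C3 proceeds with inversion at C3 and leaves C4 as the free alcohol, giving the target C3/C4 configuration.

**Step 13**
Reactants: 17
Product: 18, C4 octanoate
Conditions: octanoyl chloride, pyridine, DMAP, CH2Cl2, 0 °C
Reagents that add atoms: octanoyl chloride, CCCCCCCC(=O)Cl
Why: Acylation of the hindered C4 alcohol installs the octanoate with retention.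

**Step 14**
Reactants: 18
Product: 19, lactol (C9 epimeric mixture)
Conditions: DIBAL-H (1.1 equiv), CH2Cl2, –78 °C
Reagents that add atoms: none
Why: The strained γ-lactone is reduced to the lactol faster than the hindered octanoate or the TBS ether; C9 stereochemistry is set in Step 15.

**Step 15**
Reactants: 19; 20, 2-iodoallyltrimethylsilane
Product: 21, THF with C8 iodoallyl (C9 set)
Conditions: BF3·OEt2, CH2Cl2, –78 °C
Reagents that add atoms: none
Why: Hosomi–Sakurai allylation of the cis-fused bicyclic oxocarbenium occurs from the convex face, placing C8 cis to H1/H10 as in the target.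

**Step 16**
Reactants: 21
Product: 22, C6 alcohol
Conditions: DDQ, CH2Cl2/pH 7 buffer, 0 °C
Reagents that add atoms: none
Why: Oxidative PMB removal leaves the vinyl iodide, silyl ether and esters intact.

**Step 17**
Reactants: 22
Product: 23, C6 aldehyde
Conditions: DMP, NaHCO3, CH2Cl2, rt
Reagents that add atoms: none
Why: Mild oxidation of the primary alcohol; no new stereocenter.

**Step 18**
Reactants: 23
Product: 24, oxonane allylic alcohol (C6 epimeric mixture)
Conditions: CrCl2 (10 equiv), NiCl2 (cat.), DMF, 0.003 M, 25 °C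
Reagents that add atoms: none
Why: Intramolecular NHK forms C6–C7, giving the C6 carbinol with the exocyclic methylene; the bicyclic THF template preorganizes the 9-membered ring. Proposed new method: NHK closure of the nine-membered oxonane of the briarellin/asbestinin type; closest known is intramolecular NHK closure of 8–9-membered rings.

**Step 19**
Reactants: 24
Product: 25, enone (C6 ketone)
Conditions: DMP, NaHCO3, CH2Cl2, rt
Reagents that add atoms: none
Why: Oxidation of the allylic alcohol removes the C6 stereo issue and gives the α-methylene ketone.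

**Step 20**
Reactants: 25
Product: 26, C11 alcohol
Conditions: HF·pyridine, pyridine, THF, 0 → 25 °C
Reagents that add atoms: none
Why: Buffered fluoride removes the secondary TBS ether without touching the octanoate or enone.

**Step 21**
Reactants: 26
Product: 27, Asbestinin 16
Conditions: Ac2O, DMAP, Et3N, CH2Cl2
Reagents that add atoms: acetic anhydride, CC(=O)OC(C)=O
Why: Acetylation of C11–OH with retention gives the target.

---

**Compound list**
1 | 2-methylfuran | Cc1ccco1 | starting material
2 | (E)-4-oxopent-2-enal | CC(=O)/C=C/C=O | intermediate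
3 | 3-(4-methoxybenzyloxy)propanal | O=CCCOCc1ccc(OC)cc1 | starting material
4 | ethyltriphenylphosphonium bromide | CC[P+](c1ccccc1)(c1ccccc1)c1ccccc1.[Br-] | starting material
5 | (Z)-4-iodopent-3-en-1-yl 4-methoxybenzyl ether | I/C(C)=C\CCOCc1ccc(OC)cc1 | intermediate
6 | racemic (3E,6Z)-5-hydroxy-6-methyl-9-(PMBO)nona-3,6-dien-2-one | CC(=O)/C=C/C(O)/C(C)=C\CCOCc1ccc(OC)cc1 | intermediate
7 | (S)-carbinol cis-epoxy alcohol | CC(=O)/C=C/[C@H](O)[C@]1(C)O[C@@H]1CCOCc1ccc(OC)cc1 | intermediate
8 | Meldrum's acid | CC1(C)OC(=O)CC(=O)O1 | starting material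
9 | methacryloyl chloride | C=C(C)C(=O)Cl | starting material
10 | 5-methacryloyl Meldrum's acid | CC1(C)OC(=O)C(C(=O)C(C)=C)C(=O)O1 | intermediate
11 | β-keto ester of 7 | CC(=O)/C=C/[C@H](OC(=O)CC(=O)C(C)=C)[C@]1(C)O[C@@H]1CCOCc1ccc(OC)cc1 | intermediate
12 | IMDA lactone, C11 TBS enol ether, C15 acetyl | CC(=O)[C@@H]1CC(C)=C(O[Si](C)(C)C(C)(C)C)[C@H]2C(=O)O[C@H]([C@]3(C)O[C@@H]3CCOCc3ccc(OC)cc3)[C@@H]12 | intermediate
13 | isopropenyl analogue of 12 | C=C(C)[C@@H]1CC(C)=C(O[Si](C)(C)C(C)(C)C)[C@H]2C(=O)O[C@H]([C@]3(C)O[C@@H]3CCOCc3ccc(OC)cc3)[C@@H]12 | intermediate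
14 | C11 alcohol | C=C(C)[C@@H]1C[C@@H](C)[C@@H](O)[C@H]2C(=O)O[C@H]([C@]3(C)O[C@@H]3CCOCc3ccc(OC)cc3)[C@@H]12 | intermediate
15 | C11 TBS ether | C=C(C)[C@@H]1C[C@@H](C)[C@@H](O[Si](C)(C)C(C)(C)C)[C@H]2C(=O)O[C@H]([C@]3(C)O[C@@H]3CCOCc3ccc(OC)cc3)[C@@H]12 | intermediate
16 | C16 primary alcohol | OC[C@H](C)[C@@H]1C[C@@H](C)[C@@H](O[Si](C)(C)C(C)(C)C)[C@H]2C(=O)O[C@H]([C@]3(C)O[C@@H]3CCOCc3ccc(OC)cc3)[C@@H]12 | intermediate
17 | oxepane, C4–OH | COc1ccc(COCC[C@@H](O)[C@]2(C)OC[C@H](C)[C@@H]3C[C@@H](C)[C@@H](O[Si](C)(C)C(C)(C)C)[C@H]4C(=O)O[C@H]2[C@@H]34)cc1 | intermediate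
18 | C4 octanoate | COc1ccc(COCC[C@@H](OC(=O)CCCCCCC)[C@]2(C)OC[C@H](C)[C@@H]3C[C@@H](C)[C@@H](O[Si](C)(C)C(C)(C)C)[C@H]4C(=O)O[C@H]2[C@@H]34)cc1 | intermediate
19 | lactol (C9 mixture) | COc1ccc(COCC[C@@H](OC(=O)CCCCCCC)[C@]2(C)OC[C@H](C)[C@@H]3C[C@@H](C)[C@@H](O[Si](C)(C)C(C)(C)C)[C@H]4C(O)O[C@H]2[C@@H]34)cc1 | intermediate
20 | 2-iodoallyltrimethylsilane | C=C(I)C[Si](C)(C)C | starting material
21 | C8 iodoallyl THF | COc1ccc(COCC[C@@H](OC(=O)CCCCCCC)[C@]2(C)OC[C@H](C)[C@@H]3C[C@@H](C)[C@@H](O[Si](C)(C)C(C)(C)C)[C@H]4[C@H](CC(I)=C)O[C@H]2[C@@H]34)cc1 | intermediate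
22 | C6 alcohol | OCC[C@@H](OC(=O)CCCCCCC)[C@]2(C)OC[C@H](C)[C@@H]3C[C@@H](C)[C@@H](O[Si](C)(C)C(C)(C)C)[C@H]4[C@H](CC(I)=C)O[C@H]2[C@@H]34 | intermediate
23 | C6 aldehyde | O=CC[C@@H](OC(=O)CCCCCCC)[C@]2(C)OC[C@H](C)[C@@H]3C[C@@H](C)[C@@H](O[Si](C)(C)C(C)(C)C)[C@H]4[C@H](CC(I)=C)O[C@H]2[C@@H]34 | intermediate
24 | oxonane allylic alcohol (C6 mixture) | OC1C[C@@H](OC(=O)CCCCCCC)[C@]2(C)OC[C@H](C)[C@@H]3C[C@@H](C)[C@@H](O[Si](C)(C)C(C)(C)C)[C@H]4[C@H](CC1=C)O[C@H]2[C@@H]34 | intermediate
25 | enone, C11 OTBS | O=C1C[C@@H](OC(=O)CCCCCCC)[C@]2(C)OC[C@H](C)[C@@H]3C[C@@H](C)[C@@H](O[Si](C)(C)C(C)(C)C)[C@H]4[C@H](CC1=C)O[C@H]2[C@@H]34 | intermediate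
26 | C11 alcohol | O=C1C[C@@H](OC(=O)CCCCCCC)[C@]2(C)OC[C@H](C)[C@@H]3C[C@@H](C)[C@@H](O)[C@H]4[C@H](CC1=C)O[C@H]2[C@@H]34 | intermediate
27 | Asbestinin 16 | O=C1C[C@@H](OC(=O)CCCCCCC)[C@]2(C)OC[C@H](C)[C@@H]3C[C@@H](C)[C@@H](OC(C)=O)[C@H]4[C@H](CC1=C)O[C@H]2[C@@H]34 | target

**Total steps:** 21. **Longest linear sequence:** 19 (Steps 1, 3, 4, 6–21).

**Three steps most likely to fail**
1. **Step 7 (IMDA).** The ester-tether geometry, the silyl-enol formation next to a tertiary epoxide, and the cis-lactone/exo-side-chain outcome are all uncertain. Fallback: use an ether-tethered IMDA (allyl pentadienyl ether, which gives the cis-fused tetrahydrofuran directly), then oxidize C9 with RuO4 to the lactone.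
2. **Step 9 (C12/C11 stereochemistry).** Kinetic protonation may erode to the thermodynamic Me-equatorial epimer. Fallback: convert the C11 ketone to the enol triflate, reduce it (Pd/HCO2H) to the Δ11,12 alkene, hydroborate from the convex face (C11–OH up, Me down), then invert C11 by Mitsunobu.
3. **Step 18 (nine-membered NHK closure).** Oligomerization or poor conversion is possible. Fallback: form the oxonane by ring-closing metathesis of a C5=C6 (or C7=C8) diene to an oxonene, then functionalize the alkene to the C6 enone.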